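## Retrosynthetic overview

1. Menaquinone-8 ⇐ oxidative demethylation of menaquinol-8 dimethyl ether. Ring A (benzo) and ring B (quinone) come intact from menadione, so no ring is formed in the route.
2. Key disconnection: the C(sp2)–C(sp3) bond between the vinylic CH of prenyl unit 4 and its allylic CH2. In the forward direction this is a one-pot three-component union of a C23 terminal enyne, one CH3 of Me3Al and a C16 homoallylic iodide that already carries the masked naphthoquinone.
3. Enabling feature: in the C(CH3)=CH–CH2 group of unit 4 the CH3 and the CH2 are cis, which is the signature of syn Me–Al addition to a terminal C≡CH. That CH2 is also a primary, unbranched carbon two atoms from C(CH3)= of unit 3, so it suits SN2-like insertion of zerovalent palladium and maps back onto the end carbon of a 1,3-diene.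
4. Iodide ⇐ hydrozirconation/iodinolysis of the diene ⇐ Wittig methylenation ⇐ E-selective SeO2 oxidation of the terminal CH3 of the farnesyl arene ⇐ aryl Grignard reagent + farnesyl bromide.
5. Enyne ⇐ geranylgeranyl bromide + dilithiopropyne.

Key step: step 10

Remark: prenyl units are counted from ring B (unit 1) to the chain end (unit 8). Geranylgeraniol and farnesyl bromide are taken as the commercial all-E isomers. The target has no stereocentre, only seven E alkenes.

## Route

Step 1
Reactants: 1 menadione
Product: 3 menadiol dimethyl ether (1,4-dimethoxy-2-methylnaphthalene), via menadiol 2 (not isolated)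
Conditions: Na2S2O4, n-Bu4NBr (cat.), THF/H2O, rt; then aq KOH, Me2SO4, rt, N2
Reagents that add atoms: dimethyl sulfate, COS(=O)(=O)OC
Why: Reductive methylation, in which Na2S2O4 reduces the quinone to hydroquinone 2 and its dianion is O-methylated twice (Williamson ether synthesis) before air can reoxidise it; no stereocentre is involved.

Step 2
Reactants: 3 menadiol dimethyl ether
Product: 4 bromoarene (2-bromo-1,4-dimethoxy-3-methylnaphthalene)
Conditions: Br2, CH2Cl2, 0 °C
Reagents that add atoms: bromine, BrBr
Why: Electrophilic aromatic bromination goes to C3, the only free position of the doubly methoxy-activated ring B.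

Step 3
Reactants: 4 bromoarene; 5 (2E,6E)-farnesyl bromide
Product: 7 farnesyl arene (2-[(2E,6E)-3,7,11-trimethyldodeca-2,6,10-trienyl]-1,4-dimethoxy-3-methylnaphthalene), via arylmagnesium bromide 6 (not isolated)
Conditions: 4, Mg, THF, reflux; CuBr·SMe2 (10 mol %), 0 °C; then 5, 0 °C to rt
Reagents that add atoms: none
Why: Copper-catalysed Grignard coupling with an allylic bromide, in which the aryl copper species attacks the primary carbon of 5 (SN2, not SN2', because the γ-carbon is fully substituted), so the 2E and 6E alkenes are carried over unchanged.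

Step 4
Reactants: 7 farnesyl arene
Product: 8 allylic alcohol ((2E,6E,10E)-12-(1,4-dimethoxy-3-methylnaphthalen-2-yl)-2,6,10-trimethyldodeca-2,6,10-trien-1-ol)
Conditions: SeO2 (0.2 equiv), t-BuOOH (2.5 equiv), salicylic acid (0.1 equiv), CH2Cl2, 0 °C to rt, stopped at partial conversion, 7 recycled
Reagents that add atoms: tert-butyl hydroperoxide, CC(C)(C)OO
Why: Riley-type allylic hydroxylation (ene reaction, then [2,3]-sigmatropic shift) prefers the least hindered terminal isopropylidene group and oxidises only the CH3 trans to the chain, which sets the E geometry of the unit 3 alkene.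

Step 5
Reactants: 8 allylic alcohol
Product: 9 enal ((2E,6E,10E)-12-(1,4-dimethoxy-3-methylnaphthalen-2-yl)-2,6,10-trimethyldodeca-2,6,10-trienal)
Conditions: activated MnO2 (excess), CH2Cl2, rt
Reagents that add atoms: none
Why: MnO2 oxidises allylic alcohols selectively to enals under neutral conditions without E/Z isomerisation and leaves the aryl ethers and isolated alkenes alone.

Step 6
Reactants: 9 enal
Product: 10 diene (1,4-dimethoxy-2-methyl-3-[(2E,6E,10E)-3,7,11-trimethyltrideca-2,6,10,12-tetraenyl]naphthalene)
Conditions: Ph3PCH3Br, n-BuLi, THF, 0 °C; then 9, −78 °C to rt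
Reagents that add atoms: methyltriphenylphosphonium bromide, C[P+](c1ccccc1)(c1ccccc1)c1ccccc1.[Br-]
Why: Wittig methylenation turns the aldehyde into the only monosubstituted C=C of the molecule, while the adjacent trisubstituted alkene takes no part and keeps its E geometry.

Step 7
Reactants: 10 diene
Product: 12 homoallylic iodide (2-[(2E,6E,10E)-13-iodo-3,7,11-trimethyltrideca-2,6,10-trienyl]-1,4-dimethoxy-3-methylnaphthalene), via alkylzirconocene chloride 11 (not isolated)
Conditions: Cp2Zr(H)Cl (1.3 equiv), THF, rt, dark; then I2, THF, 0 °C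
Reagents that add atoms: iodine, [I][I]
Why: Hydrozirconation/iodinolysis, in which Cp2Zr(H)Cl adds 1,2 only to the vinyl end of the 1,3-diene with Zr on the terminal carbon (the trisubstituted alkenes are too hindered), and I2 cleaves the C–Zr bond to the primary iodide without touching the neighbouring E alkene.

Step 8
Reactants: 13 (2E,6E,10E)-geranylgeraniol
Product: 14 (2E,6E,10E)-geranylgeranyl bromide
Conditions: PBr3 (0.4 equiv), Et2O, −10 °C; used crude
Reagents that add atoms: phosphorus tribromide, BrP(Br)Br
Why: SN2-type bromination of the primary allylic alcohol through its phosphite ester at low temperature avoids allylic transposition and keeps the 2E alkene.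

Step 9
Reactants: 14 geranylgeranyl bromide; 15 propyne
Product: 18 enyne ((5E,9E,13E)-6,10,14,18-tetramethylnonadeca-5,9,13,17-tetraen-1-yne), via dilithiopropyne 16 (not isolated), via lithium acetylide 17 (not isolated)
Conditions: 15, n-BuLi (2 equiv per 15), TMEDA, Et2O/hexane, −78 °C to rt; 14, −78 °C to rt; then H2O
Reagents that add atoms: none
Why: Propargylation of an allylic halide with dilithiopropyne, in which the more reactive propargylic carbanion is alkylated by SN2 at the primary allylic carbon, the alkene geometry is kept and the acetylide end is only protonated on quench.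

Step 10
Reactants: 18 enyne; 12 homoallylic iodide
Product: 21 menaquinol-8 dimethyl ether (1,4-dimethoxy-2-methyl-3-[(all-E)-octaprenyl]naphthalene), via alkenyldimethylalane 19 (not isolated), via alkenylzinc bromide 20 (not isolated)
Conditions: 18 (1.2 equiv), Me3Al (2 equiv), Cp2ZrCl2 (20 mol %), ClCH2CH2Cl, 0 °C to rt; volatiles removed in vacuo; ZnBr2, THF, 0 °C; then 12, Pd2(dba)3 (2 mol %), P(c-C5H9)3 (8 mol %), N-methylimidazole, THF/NMP, 80 °C
Reagents that add atoms: trimethylaluminium, C[Al](C)C
Why: Cp2ZrCl2 and Me3Al form a polarised Zr–Me/Al species that adds methyl and metal syn across the only C≡C bond of 18, methyl to the internal and metal to the terminal carbon, which gives the (E)-alkenylalane 19 (Negishi zirconium-catalysed carboalumination). ZnBr2 takes over the sp2 group with retention (20), zerovalent palladium bearing P(c-C5H9)3 inserts into the primary C–I bond of 12 by an SN2-like oxidative addition, and transmetalation followed by reductive elimination forms the vinylic CH–CH2 bond with retention. The closest known reaction types are the one-pot carboalumination/cross-coupling of alkenylalanes by way of zinc and the Pd/trialkylphosphine Negishi coupling of alkenylzinc halides with unactivated, β-hydrogen-bearing primary alkyl iodides. No ring is closed and no stereocentre is made; the one new stereo-element, the E alkene of unit 4, is fixed by the syn addition and by retention in both metal exchanges. The step needs alkyne over alkene selectivity (the four trisubstituted alkenes of 18 are inert to Me3Al/Cp2ZrCl2), alkenyl over methyl transfer (sp2 groups transfer faster and the excess Me3Al is stripped off first), and coupling over β-hydride elimination (bulky electron-rich phosphine plus N-methylimidazole). The two aryl methyl ethers hold ring B at the hydroquinone level, so no C=O group is exposed to the aluminium and zinc reagents.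

Step 11
Reactants: 21 menaquinol-8 dimethyl ether
Product: 22 menaquinone-8
Conditions: (NH4)2Ce(NO3)6 (2.5 equiv), MeCN/CH2Cl2/H2O, 0 °C
Reagents that add atoms: water, O
Why: Oxidative demethylation of a 1,4-dimethoxyarene by tetravalent cerium (two one-electron oxidations, attack of water at C1 and C4, loss of methanol) is much faster than any reaction of the isolated trisubstituted alkenes, so all seven E alkenes should survive.

## Compound list

1 | menadione (2-methylnaphthalene-1,4-dione) | CC1=CC(=O)c2ccccc2C1=O | starting material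
2 | menadiol (2-methylnaphthalene-1,4-diol) | Cc1cc(O)c2ccccc2c1O | intermediate
3 | menadiol dimethyl ether (1,4-dimethoxy-2-methylnaphthalene) | Cc1cc(OC)c2ccccc2c1OC | intermediate
4 | 2-bromo-1,4-dimethoxy-3-methylnaphthalene | Cc1c(Br)c(OC)c2ccccc2c1OC | intermediate
5 | (2E,6E)-farnesyl bromide | CC(C)=CCC/C(C)=C/CC/C(C)=C/CBr | starting material
6 | (1,4-dimethoxy-3-methylnaphthalen-2-yl)magnesium bromide | Cc1c([Mg]Br)c(OC)c2ccccc2c1OC | intermediate
7 | 2-[(2E,6E)-farnesyl]-1,4-dimethoxy-3-methylnaphthalene | CC(C)=CCC/C(C)=C/CC/C(C)=C/Cc1c(C)c(OC)c2ccccc2c1OC | intermediate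
8 | (2E,6E,10E)-12-(1,4-dimethoxy-3-methylnaphthalen-2-yl)-2,6,10-trimethyldodeca-2,6,10-trien-1-ol | OC/C(C)=C/CC/C(C)=C/CC/C(C)=C/Cc1c(C)c(OC)c2ccccc2c1OC | intermediate
9 | (2E,6E,10E)-12-(1,4-dimethoxy-3-methylnaphthalen-2-yl)-2,6,10-trimethyldodeca-2,6,10-trienal | O=C/C(C)=C/CC/C(C)=C/CC/C(C)=C/Cc1c(C)c(OC)c2ccccc2c1OC | intermediate
10 | 1,4-dimethoxy-2-methyl-3-[(2E,6E,10E)-3,7,11-trimethyltrideca-2,6,10,12-tetraenyl]naphthalene | C=C/C(C)=C/CC/C(C)=C/CC/C(C)=C/Cc1c(C)c(OC)c2ccccc2c1OC | intermediate
11 | chlorobis(cyclopentadienyl)zirconium alkyl from 10, Zr on the terminal carbon (Cp rings drawn σ-bonded) | Cl[Zr](C1C=CC=C1)(C1C=CC=C1)CC/C(C)=C/CC/C(C)=C/CC/C(C)=C/Cc1c(C)c(OC)c2ccccc2c1OC | intermediate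
12 | 2-[(2E,6E,10E)-13-iodo-3,7,11-trimethyltrideca-2,6,10-trienyl]-1,4-dimethoxy-3-methylnaphthalene | ICC/C(C)=C/CC/C(C)=C/CC/C(C)=C/Cc1c(C)c(OC)c2ccccc2c1OC | intermediate
13 | (2E,6E,10E)-geranylgeraniol | CC(C)=CCC/C(C)=C/CC/C(C)=C/CC/C(C)=C/CO | starting material
14 | (2E,6E,10E)-geranylgeranyl bromide | CC(C)=CCC/C(C)=C/CC/C(C)=C/CC/C(C)=C/CBr | intermediate
15 | propyne | CC#C | starting material
16 | 1,3-dilithiopropyne | [Li]CC#C[Li] | intermediate
17 | lithium acetylide of 18 | CC(C)=CCC/C(C)=C/CC/C(C)=C/CC/C(C)=C/CCC#C[Li] | intermediate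
18 | (5E,9E,13E)-6,10,14,18-tetramethylnonadeca-5,9,13,17-tetraen-1-yne | CC(C)=CCC/C(C)=C/CC/C(C)=C/CC/C(C)=C/CCC#C | intermediate
19 | dimethyl[(1E,5E,9E,13E)-2,6,10,14,18-pentamethylnonadeca-1,5,9,13,17-pentaenyl]alane | CC(C)=CCC/C(C)=C/CC/C(C)=C/CC/C(C)=C/CC/C(C)=C/[Al](C)C | intermediate
20 | [(1E,5E,9E,13E)-2,6,10,14,18-pentamethylnonadeca-1,5,9,13,17-pentaenyl]zinc bromide | CC(C)=CCC/C(C)=C/CC/C(C)=C/CC/C(C)=C/CC/C(C)=C/[Zn]Br | intermediate
21 | menaquinol-8 dimethyl ether (all-E) | CC(C)=CCC/C(C)=C/CC/C(C)=C/CC/C(C)=C/CC/C(C)=C/CC/C(C)=C/CC/C(C)=C/CC/C(C)=C/Cc1c(C)c(OC)c2ccccc2c1OC | intermediate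
22 | menaquinone-8 | CC(C)=CCC/C(C)=C/CC/C(C)=C/CC/C(C)=C/CC/C(C)=C/CC/C(C)=C/CC/C(C)=C/CC/C(C)=C/CC1=C(C)C(=O)c2ccccc2C1=O | target

## Step count and risks

Total step count: 11. Longest linear sequence: 9 steps (steps 1 to 7, 10 and 11).

**Step 10.**
- Risks:
  - Methyl transfer from aluminium or zinc to the alkylpalladium intermediate.
  - β-Hydride elimination of the homoallylpalladium species back to the conjugated diene.
  - Carry-through of the minor regiochemical mode of carbometalation into a product that is hard to purify.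
- Fallback (sets out from 18 and 10, comes back at 21): the polarity of the two carbons is exchanged.
  - Enyne 18 is carboaluminated as before (19) and quenched with I2 to the isolable and purifiable (E)-alkenyl iodide F1.
  - Diene 10 is hydroborated at its vinyl group with 9-BBN-H to the B-alkyl-9-BBN F2.
  - The two are joined by a B-alkyl Suzuki–Miyaura coupling (PdCl2(dppf), AsPh3, Cs2CO3, DMF/THF/H2O, rt) to give 21. Step 7 is then not needed.

**Step 7.**
- Risks:
  - Migration of zirconium by β-hydride elimination and re-addition towards the allylic position.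
  - Incomplete hydrozirconation.
  - Electrophilic attack of iodine on the chain.
- Fallback (sets out from 10, comes back at 12): the C–I bond is made by substitution at an alcohol instead of by cleavage of a carbon–metal bond.
  - Dicyclohexylborane adds to the vinyl group to give the trialkylborane F3.
  - NaOH/H2O2 converts it into the homoallylic alcohol F4.
  - An Appel-type iodination (I2, PPh3, imidazole, CH2Cl2, 0 °C) gives 12.

**Step 4.**
- Risks:
  - Poor site selectivity among the three trisubstituted alkenes and the doubly activated ArCH2 position.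
  - Over-oxidation.
  - Low conversion.
- Fallback (sets out from 7, comes back at 9): the terminal isopropylidene group is cut off and the E-enal is rebuilt by olefination.
  - Terminal-selective bromohydrin formation (NBS, THF/H2O, 0 °C) gives the bromohydrin F5.
  - K2CO3/MeOH closes it to the terminal epoxide F6.
  - H5IO6 (THF/H2O) cleaves it to the aldehyde F7.
  - An E-selective Wittig reaction with the stabilised ylide Ph3P=C(CH3)CHO (toluene, reflux) gives 9. Step 5 is then not needed.

## Further compounds

F1 | step 10 | (1E,5E,9E,13E)-1-iodo-2,6,10,14,18-pentamethylnonadeca-1,5,9,13,17-pentaene | CC(C)=CCC/C(C)=C/CC/C(C)=C/CC/C(C)=C/CC/C(C)=C/I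
F2 | step 10 | B-alkyl-9-BBN from 10 (boron on the terminal carbon) | C1CCC2CCCC1B2CC/C(C)=C/CC/C(C)=C/CC/C(C)=C/Cc1c(C)c(OC)c2ccccc2c1OC
F3 | step 7 | dicyclohexyl(alkyl)borane from 10 (boron on the terminal carbon) | C1CCCCC1B(C1CCCCC1)CC/C(C)=C/CC/C(C)=C/CC/C(C)=C/Cc1c(C)c(OC)c2ccccc2c1OC
F4 | step 7 | (3E,7E,11E)-13-(1,4-dimethoxy-3-methylnaphthalen-2-yl)-3,7,11-trimethyltrideca-3,7,11-trien-1-ol | OCC/C(C)=C/CC/C(C)=C/CC/C(C)=C/Cc1c(C)c(OC)c2ccccc2c1OC
F5 | step 4 | (6E,10E)-3-bromo-12-(1,4-dimethoxy-3-methylnaphthalen-2-yl)-2,6,10-trimethyldodeca-6,10-dien-2-ol (racemic) | CC(C)(O)C(Br)CC/C(C)=C/CC/C(C)=C/Cc1c(C)c(OC)c2ccccc2c1OC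
F6 | step 4 | terminal 10,11-epoxide of 7 (racemic) | CC1(C)OC1CC/C(C)=C/CC/C(C)=C/Cc1c(C)c(OC)c2ccccc2c1OC
F7 | step 4 | (4E,8E)-10-(1,4-dimethoxy-3-methylnaphthalen-2-yl)-4,8-dimethyldeca-4,8-dienal | O=CCC/C(C)=C/CC/C(C)=C/Cc1c(C)c(OC)c2ccccc2c1OC
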